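The data were computed with made-up constants.

**Reading time.** At 3.0 min we read how much electrophile has reacted. Tuesday's run has 83.8% product after 2.00 min and 85.0% after 3.00 min, while Sunday's run, with more free base, goes from 92.4% after 1.50 min to 96.3% after 3.00 min. So we ask which of these two courses each new flask will follow.

| setting | Tuesday's | Sunday's | elm | oak | maple |
|---|---|---|---|---|---|
| electrophile | 0.020 M | 0.020 M | 0.020 M | 0.020 M | 0.020 M |
| nucleophile | 0.021 M | 0.021 M | 0.0210 M | 0.0210 M | 0.0210 M |
| free base | 12 mM | 47 mM | 10.0 mM | 20.0 mM | 40.0 mM |
| remark | run made earlier | run made earlier |  |  |  |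
| time |  |  | 3.0 min | 3.0 min | 3.0 min |

- Tuesday's (time / min: electrophile / %, product / %): 0.250: 39.1, 60.7; 0.417: 30.5, 71.6; 0.667: 22.9, 77.6; 1.00: 19.9, 80.1; 2.00: 16.5, 83.8; 3.00: 15.9, 85.0
- Sunday's (time / min: electrophile / %, product / %): 0.200: 42.6, 56.4; 0.667: 17.6, 83.3; 1.00: 12.0, 88.1; 1.50: 7.8, 92.4; 2.50: 4.5, 95.4; 3.00: 3.1, 96.3

(standard deviation of a reading: 0.5 percentage points)



1. part of the electrophile that has reacted at the end, elm
2. part of the electrophile that has reacted at the end, oak
3. part of the electrophile that has reacted at the end, maple
4. what raising the concentration of free base from its lowest to its highest value here does to the part of the electrophile that has reacted (changes below 5 percentage points count as none) (it falls / no change / it rises)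

**Two amounts.** We follow one electrophile molecule. We suppose that on reacting it takes one nucleophile and sets free one acid, which must then take a free base or a second nucleophile. Each reacted electrophile therefore costs two units from one pool, [nucleophile] + [free base]. The demand is two units for each electrophile charged. For elm, pool over demand gives 77.5%; we call this ratio the stall share. Where the pool is smaller than the demand, it is the limiting reagent.

**Our reckoning.** Tuesday's stall share is 82.5%, and its last reading stands above that. Adding the same excess, we expect about 80.0% for elm. In oak the pool exceeds the demand, as it does in maple, so we expect both near Sunday's 96.3%.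

**The forecast.** It reasons that “Free base takes it up first, then nucleophile is protonated and lost”. It gives 79%, 95% and 96.8%, and says it rises.

**The flask.** Elm gives 79.9%, oak 96.0% and maple 96.9%: it rises, by 17 percentage points.

    acid set free + free base ⇌ salt of the base, settled at all times (K = 1.10 × 10⁶ /M)
    nucleophile + acid set free ⇌ protonated nucleophile, settled at all times (K = 32000 /M)
    electrophile + nucleophile → acid set free + product (k = 310 /M/min)

**Beyond the stall.** Elm ends 2.4 points above its stall share and holds 0.00109 M of acid set free, which is 2.74% of the demand. A flask like elm but with 0.0060 M free base has a stall share of 67.5%. It holds 0.00172 M of acid set free, or 4.30% of the demand, and gives 71.5%.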